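The trap in these runs is to book all starting material that vanished without giving target as one waste, when it may have left by two doors that cost the coupling partner differently.

the same everywhere: starting material 0.010 M

|  | coupling partner | initiator | remark | time |
|---|---|---|---|---|
| midnight | 10 mM (in portions, 3) | 0.37 mM | run made earlier; portions every 50 min |  |
| autumn | 10 mM (in portions, 3) | 1.5 mM | run made earlier; portions every 50 min |  |
| flask | 10.0 mM (in portions, 3) | 0.74 mM | the portions of coupling partner follow each other after 50 min, the first at the start | 15 d |

| run | time / d | target / % | starting material / % |
|---|---|---|---|
| midnight | 1.67 | 38.6 | 24.5 |
| midnight | 4.00 | 37.4 | 24.1 |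
| midnight | 8.00 | 37.6 | 23.4 |
| midnight | 12.0 | 39.3 | 24.4 |
| autumn | 1.67 | 57.4 | 0 |
| autumn | 4.00 | 59.3 | 0.4 |
| autumn | 8.00 | 55.1 | 0 |
| autumn | 12.0 | 55.9 | 0.7 |

(readings scatter by 1 percentage point)

- a reading or a percentage of target counts all its forms, free or not
- the reaction counts as stopped when no species that holds the starting material changes by six tenths of a point or more over the second half of the time

* which holds at 15 d: what has brought the reaction to rest, or that it has not come to rest (all of the starting material has reacted / the coupling partner has run out first / it is still moving)
* amount of target at 15 d, in percent of the starting material charged

I took the equimolar charge as the zero of my scale: the partner came to 100% of the starting material, and each point of target costs one point of it. The midnight run rested at 24.1% starting material and 38.2% target, and I read that stop as the partner, the limiting reagent, being paid out. I supposed that target takes a second partner to become over-reaction product, which puts that product at 30.9%. That left 6.79% of the starting material gone without partner, close to two chain ends per initiator charged, 7.40%.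

For this flask, that initiator toll, the starting material leaving without partner, is 14.8%. If the whole partner charge is consumed at these equal charges, the balances say that target is the whole charge less two points for each point left or tolled.

One number was wanting: the selectivity, target over over-reaction product. It read 1.24 at midnight and, on the same bill, 2.64 in the autumn run. Their geometric middle, 1.81, gave 47.5% target.

The weak link was the autumn bill, which supposes the partner consumed. With that run's toll of 30.0% and 0.275% starting material, the rule gives 39.5% target, but the readings averaged 56.9%. So I read the autumn run as stopped with partner to spare, and dropped its ratio and the middle built on it. I assumed instead that chains end in pairs, so that target-making goes with the square root of the initiator, while over-reaction needs no chain. From midnight, the ratio became 1.75, which gives 46.7% target and 11.8% starting material left, so I expected the partner to go first.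

The forecast said "the coupling partner has run out first" with 50% target, holding that “Raising the initiator makes coupling compete better”. The flask gave "the coupling partner has run out first" with 46.5% target, crystals counted.

    initiator → 2 initiating radical (k = 8.20 × 10⁻⁶ s⁻¹)
    starting material + initiating radical → capped initiator + first chain carrier (k = 1.70 × 10⁵ L mol⁻¹ s⁻¹)
    coupling partner + first chain carrier → target + second chain carrier (k = 8600 L mol⁻¹ s⁻¹)
    starting material + second chain carrier → by-product + first chain carrier (k = 3000 L mol⁻¹ s⁻¹)
    2 first chain carrier → ended chains (k = 6.00 × 10⁷ L mol⁻¹ s⁻¹)
    coupling partner + target → over-reaction product (k = 0.0110 L mol⁻¹ s⁻¹)
    crystals ⇌ target, rate k7*(cs7 - [target]) while solid is left; crystals form when [target] > cs7 (solubility = 4.40 mM, k = 0.00120 s⁻¹)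

In the flask, half of the target-making was done by 0.103 d and half of the over-reaction by 0.144 d, both while coupling partner was present. By 7.50 d coupling partner stood at 0%, with 12.0% starting material and 46.5% target. Ended chains reached 14.8% against the toll of 14.8%, and the rule with 12.0% left gives 46.4%. The neighbour charged with 4.4 × 10⁻⁴ M of initiator has a toll of 8.80%; it kept 21.2% starting material, the rule gives 40.0%, and it held 39.9% target.

The readings are simulated with constants of no real substance; the scatter is artificial.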